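The route rests on disconnecting ring A at C4a–C8a and C5–C6. Ring A carries three mutually meta oxygens (on C5, C7 and C8a) and one carbon substituent (C4 on C4a), which is exactly the pattern that a vinylketene from 3-benzyloxycyclobutenone and a siloxyalkyne deliver in a single thermal benzannulation. In one operation that step builds the whole phloroglucinol ring regiospecifically and liberates only the C8a phenol, which afterwards opens a neighbouring cis-aryl epoxide at C2 with inversion to close ring C as the 2,3-cis flavan-3-ol. The precursor is therefore a triisopropylsiloxyalkyne carrying, one methylene away, the enantioenriched (2S,3R)-epoxide of a Z-styrene.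

Key step: step 6

Remark on the chemistry: the facial sense of the (S,S)-Jacobsen catalyst is assigned by analogy with cis-β-methylstyrene, which it converts into the benzylic-S cis-epoxide.

Step 1
Reactants: 1 (4-bromobut-1-yn-1-yl)trimethylsilane
Product: 2 triphenyl[4-(trimethylsilyl)but-3-yn-1-yl]phosphonium bromide
Conditions: PPh3, MeCN, reflux; precipitation with Et2O
Reagents that add atoms: triphenylphosphine, c1ccc(cc1)P(c1ccccc1)c1ccccc1
Why: SN2 quaternisation of triphenylphosphine by the primary bromide (phosphonium salt formation) should be clean, and the C-silyl cap removes the acidic alkyne proton that would otherwise compete with ylide formation in step 2.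

Step 2
Reactants: 2 triphenyl[4-(trimethylsilyl)but-3-yn-1-yl]phosphonium bromide; 3 3,4-bis(benzyloxy)benzaldehyde
Product: 6 1,2-bis(benzyloxy)-4-[(1Z)-pent-1-en-4-yn-1-yl]benzene, via phosphorus ylide 4 (not isolated), via silyl enyne 5 (not isolated)
Conditions: NaN(SiMe3)2, THF, −78 °C; then 3, −78 °C → rt; then MeOH, K2CO3 (0.3 equiv), rt
Reagents that add atoms: none
Why: Wittig olefination with a non-stabilised ylide under lithium-free conditions should close the kinetic cis-oxaphosphetane and give the Z-alkene, after which carbonate-catalysed methanolysis of the alkynyl C–Si bond in the same flask frees the terminal alkyne under conditions mild enough to leave the skipped enyne unisomerised.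

Step 3
Reactants: 6 1,2-bis(benzyloxy)-4-[(1Z)-pent-1-en-4-yn-1-yl]benzene
Product: 7 (2S,3R)-2-[3,4-bis(benzyloxy)phenyl]-3-(prop-2-yn-1-yl)oxirane
Conditions: (S,S)-[N,N'-bis(3,5-di-tert-butylsalicylidene)-1,2-cyclohexanediaminato]MnCl (Jacobsen catalyst, 5 mol%), mCPBA, NMO, CH2Cl2, −78 °C; cold aq. NaOH work-up
Reagents that add atoms: mCPBA, O=C(OO)c1cccc(Cl)c1
Why: Jacobsen–Katsuki epoxidation is at its best with aryl-conjugated cis-disubstituted olefins, so the oxomanganese species of the (S,S)-catalyst should add to one enantioface and set both stereocentres at once as the cis-(2S,3R)-epoxide, the anhydrous low-temperature variant limiting leakage to the trans-epoxide and acid damage while the non-conjugated alkyne is left alone.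

Step 4
Reactants: 7 (2S,3R)-2-[3,4-bis(benzyloxy)phenyl]-3-(prop-2-yn-1-yl)oxirane
Product: 10 (2S,3R)-2-[3,4-bis(benzyloxy)phenyl]-3-[3-(triisopropylsilyloxy)prop-2-yn-1-yl]oxirane, via lithium acetylide 8 (not isolated), via lithium ynolate 9 (not isolated)
Conditions: LiN(SiMe3)2, THF, −78 °C; LiOOtBu (from tBuOOH and LiN(SiMe3)2), −78 → 0 °C; TIPSCl, −78 °C → rt
Reagents that add atoms: tert-butyl hydroperoxide (as LiOOtBu), CC(C)(C)OO; chlorotriisopropylsilane, CC(C)[Si](Cl)(C(C)C)C(C)C
Why: Deprotonation gives the lithium acetylide, electrophilic oxygen transfer from LiOOtBu turns it into the lithium ynolate, and O-silylation with the bulky chlorosilane gives the isolable silyl ynol ether (acetylide oxidation followed by ynolate silylation), the medium staying basic throughout and the chloride being preferred to a silyl triflate so that no Lewis acid meets the aryl epoxide, whose stereocentres are untouched.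

Step 5
Reactants: 11 3-ethoxycyclobut-2-en-1-one
Product: 12 3-(benzyloxy)cyclobut-2-en-1-one
Conditions: BnOH (3 equiv), CSA (5 mol%), toluene, 30 °C, reduced pressure; Et3N quench
Reagents that add atoms: benzyl alcohol, OCc1ccccc1
Why: Acid-catalysed addition–elimination of benzyl alcohol at the β-carbon of the vinylogous ester (transetherification) should exchange the alkoxy group, the equilibrium being driven by stripping ethanol at a temperature well below the electrocyclic opening of the cyclobutenone.

Step 6
Reactants: 10 (2S,3R)-2-[3,4-bis(benzyloxy)phenyl]-3-[3-(triisopropylsilyloxy)prop-2-yn-1-yl]oxirane; 12 3-(benzyloxy)cyclobut-2-en-1-one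
Product: 13 5-(benzyloxy)-2-{[(2R,3S)-3-[3,4-bis(benzyloxy)phenyl]oxiran-2-yl]methyl}-3-(triisopropylsilyloxy)phenol
Conditions: toluene (0.2 M), 2,6-di-tert-butyl-4-methylpyridine (0.1 equiv), 90–110 °C, slow addition of 12 (1.1 equiv); chromatography on Et3N-deactivated SiO2
Reagents that add atoms: none
Why: Heating opens 12 by 4π-electrocyclic cleavage of its C1–C4 bond to the (2-benzyloxyvinyl)ketene, whose electrophilic carbonyl carbon (the future C8a) is attacked by the nucleophilic, chain-bearing carbon of the ynol ether (C4a) in a regiospecific [2+2] cycloaddition that also joins the siloxy carbon (C5) to the ketene α-carbon (C6). The resulting 4-vinylcyclobutenone reopens by a second 4π-electrocyclic cleavage to a dienylketene, and ring A closes by 6π-electrocyclisation (C8–C8a) followed by tautomerisation to the phenol. This is the Danheiser benzannulation of a cyclobutenone with a siloxyalkyne. No stereocentre is created, and the two epoxide carbons are spectators that keep their configuration. The regiochemistry needed (oxygen on C5, C7 and C8a, chain on C4a) is dictated by the polarity of ketene and ynol ether. The chemoselectivity needed is survival of the acid-labile aryl epoxide beside the new phenol, which should be secured by the neutral aprotic medium, the hindered pyridine as proton scavenger, slow addition of 12 so that no ketene is left to acylate the phenol, and the lowest workable temperature.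

Step 7
Reactants: 13 5-(benzyloxy)-2-{[(2R,3S)-3-[3,4-bis(benzyloxy)phenyl]oxiran-2-yl]methyl}-3-(triisopropylsilyloxy)phenol
Product: 14 (2R,3R)-7-(benzyloxy)-2-[3,4-bis(benzyloxy)phenyl]-5-(triisopropylsilyloxy)-3,4-dihydro-2H-chromen-3-ol
Conditions: CSA (5 mol%), CH2Cl2, −40 → 0 °C; Et3N quench
Reagents that add atoms: none
Why: Brønsted-acid activation lets the phenol open the epoxide at the benzylic carbon C2, where the electron-rich aryl group stabilises the developing positive charge (6-endo over 5-exo epoxide opening), and the SN2-like backside attack in a non-polar solvent at low temperature inverts C2 while C3 is retained, so the cis-epoxide should give the 2,3-cis (2R,3R) flavan-3-ol.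

Step 8
Reactants: 14 (2R,3R)-7-(benzyloxy)-2-[3,4-bis(benzyloxy)phenyl]-5-(triisopropylsilyloxy)-3,4-dihydro-2H-chromen-3-ol; 15 4-(benzyloxy)benzoic acid
Product: 16 (2R,3R)-7-(benzyloxy)-2-[3,4-bis(benzyloxy)phenyl]-5-(triisopropylsilyloxy)-3,4-dihydro-2H-chromen-3-yl 4-(benzyloxy)benzoate
Conditions: DCC, DMAP, CH2Cl2, 0 °C → rt
Reagents that add atoms: none
Why: Steglich esterification (carbodiimide activation and acyl transfer by DMAP) should acylate the only free hydroxyl group, the axial secondary C3–OH, without touching C2 or C3.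

Step 9
Reactants: 16 (2R,3R)-7-(benzyloxy)-2-[3,4-bis(benzyloxy)phenyl]-5-(triisopropylsilyloxy)-3,4-dihydro-2H-chromen-3-yl 4-(benzyloxy)benzoate
Product: 17 (2R,3R)-7-(benzyloxy)-2-[3,4-bis(benzyloxy)phenyl]-5-hydroxy-3,4-dihydro-2H-chromen-3-yl 4-(benzyloxy)benzoate
Conditions: Bu4NF, AcOH (1:1), THF, 0 °C
Reagents that add atoms: none
Why: Fluoride cleaves the aryl silyl ether readily because phenoxide is a good leaving group on silicon (desilylation), and buffering with acetic acid keeps the medium from becoming basic enough to cleave or shift the ester or to open ring C.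

Step 10
Reactants: 17 (2R,3R)-7-(benzyloxy)-2-[3,4-bis(benzyloxy)phenyl]-5-hydroxy-3,4-dihydro-2H-chromen-3-yl 4-(benzyloxy)benzoate
Product: 18 (2R,3R)-2-(3,4-dihydroxyphenyl)-5,7-dihydroxy-3,4-dihydro-2H-chromen-3-yl 4-hydroxybenzoate
Conditions: H2 (1 atm), Pd(OH)2/C, THF/MeOH, rt
Reagents that add atoms: none
Why: Catalytic hydrogenolysis over Pd(OH)2/C should remove all four O-benzyl groups under neutral conditions, faster than the cyclic benzylic C2–O1 bond is cleaved, leaving the ester and both stereocentres intact.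

Compound list
1 | (4-bromobut-1-yn-1-yl)trimethylsilane | C[Si](C)(C)C#CCCBr | starting material
2 | triphenyl[4-(trimethylsilyl)but-3-yn-1-yl]phosphonium bromide | C[Si](C)(C)C#CCC[P+](c1ccccc1)(c1ccccc1)c1ccccc1.[Br-] | intermediate
3 | 3,4-bis(benzyloxy)benzaldehyde | O=Cc1ccc(OCc2ccccc2)c(OCc2ccccc2)c1 | starting material
4 | triphenyl[4-(trimethylsilyl)but-3-yn-1-ylidene]phosphorane (phosphorus ylide) | C[Si](C)(C)C#CCC=P(c1ccccc1)(c1ccccc1)c1ccccc1 | intermediate
5 | {(4Z)-5-[3,4-bis(benzyloxy)phenyl]pent-4-en-1-yn-1-yl}trimethylsilane (silyl enyne) | C[Si](C)(C)C#CC/C=C\c1ccc(OCc2ccccc2)c(OCc2ccccc2)c1 | intermediate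
6 | 1,2-bis(benzyloxy)-4-[(1Z)-pent-1-en-4-yn-1-yl]benzene | C#CC/C=C\c1ccc(OCc2ccccc2)c(OCc2ccccc2)c1 | intermediate
7 | (2S,3R)-2-[3,4-bis(benzyloxy)phenyl]-3-(prop-2-yn-1-yl)oxirane | C#CC[C@H]1O[C@H]1c1ccc(OCc2ccccc2)c(OCc2ccccc2)c1 | intermediate
8 | lithium acetylide of 7 | [Li]C#CC[C@H]1O[C@H]1c1ccc(OCc2ccccc2)c(OCc2ccccc2)c1 | intermediate
9 | lithium ynolate, lithium 3-{(2R,3S)-3-[3,4-bis(benzyloxy)phenyl]oxiran-2-yl}prop-1-yn-1-olate | [Li]OC#CC[C@H]1O[C@H]1c1ccc(OCc2ccccc2)c(OCc2ccccc2)c1 | intermediate
10 | (2S,3R)-2-[3,4-bis(benzyloxy)phenyl]-3-[3-(triisopropylsilyloxy)prop-2-yn-1-yl]oxirane | CC(C)[Si](C(C)C)(C(C)C)OC#CC[C@H]1O[C@H]1c1ccc(OCc2ccccc2)c(OCc2ccccc2)c1 | intermediate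
11 | 3-ethoxycyclobut-2-en-1-one | CCOC1=CC(=O)C1 | starting material
12 | 3-(benzyloxy)cyclobut-2-en-1-one | O=C1C=C(OCc2ccccc2)C1 | intermediate
13 | 5-(benzyloxy)-2-{[(2R,3S)-3-[3,4-bis(benzyloxy)phenyl]oxiran-2-yl]methyl}-3-(triisopropylsilyloxy)phenol | Oc1cc(OCc2ccccc2)cc(O[Si](C(C)C)(C(C)C)C(C)C)c1C[C@H]1O[C@H]1c1ccc(OCc2ccccc2)c(OCc2ccccc2)c1 | intermediate
14 | (2R,3R)-7-(benzyloxy)-2-[3,4-bis(benzyloxy)phenyl]-5-(triisopropylsilyloxy)-3,4-dihydro-2H-chromen-3-ol | O[C@@H]1Cc2c(O[Si](C(C)C)(C(C)C)C(C)C)cc(OCc3ccccc3)cc2O[C@@H]1c1ccc(OCc2ccccc2)c(OCc2ccccc2)c1 | intermediate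
15 | 4-(benzyloxy)benzoic acid | O=C(O)c1ccc(OCc2ccccc2)cc1 | starting material
16 | (2R,3R)-7-(benzyloxy)-2-[3,4-bis(benzyloxy)phenyl]-5-(triisopropylsilyloxy)-3,4-dihydro-2H-chromen-3-yl 4-(benzyloxy)benzoate | O=C(O[C@@H]1Cc2c(O[Si](C(C)C)(C(C)C)C(C)C)cc(OCc3ccccc3)cc2O[C@@H]1c1ccc(OCc2ccccc2)c(OCc2ccccc2)c1)c1ccc(OCc2ccccc2)cc1 | intermediate
17 | (2R,3R)-7-(benzyloxy)-2-[3,4-bis(benzyloxy)phenyl]-5-hydroxy-3,4-dihydro-2H-chromen-3-yl 4-(benzyloxy)benzoate | O=C(O[C@@H]1Cc2c(O)cc(OCc3ccccc3)cc2O[C@@H]1c1ccc(OCc2ccccc2)c(OCc2ccccc2)c1)c1ccc(OCc2ccccc2)cc1 | intermediate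
18 | (2R,3R)-2-(3,4-dihydroxyphenyl)-5,7-dihydroxy-3,4-dihydro-2H-chromen-3-yl 4-hydroxybenzoate (epicatechin 3-O-p-hydroxybenzoate) | O=C(O[C@@H]1Cc2c(O)cc(O)cc2O[C@@H]1c1ccc(O)c(O)c1)c1ccc(O)cc1 | target

Total step count: 10. Longest linear sequence: 9 steps (steps 1–4 and 6–10); step 5 is the one-step side branch.

Steps most likely to fail

1. Step 6. The aryl epoxide may ionise under heat or under the influence of the newly formed phenol, leading to a hydride-shift rearrangement or to premature, non-stereospecific ring closure. This becomes worse if the vinylogous-ester cyclobutenone opens slowly and the temperature has to be raised. The fallback moves the epoxidation behind the annulation, so that only a thermally robust Z-alkene meets the hot ketene. It sets out from enyne 6. The acetylide oxidation and silylation of step 4 should give the siloxy enyne {[(4Z)-5-[3,4-bis(benzyloxy)phenyl]pent-4-en-1-yn-1-yl]oxy}triisopropylsilane F1. Heating F1 with 12 (toluene or xylene, 110–140 °C) should give the allyl phenol 5-(benzyloxy)-2-{(2Z)-3-[3,4-bis(benzyloxy)phenyl]prop-2-en-1-yl}-3-(triisopropylsilyloxy)phenol F2. Acetylation (Ac2O, Et3N, DMAP) then masks the phenol as 5-(benzyloxy)-2-{(2Z)-3-[3,4-bis(benzyloxy)phenyl]prop-2-en-1-yl}-3-(triisopropylsilyloxy)phenyl acetate F3. Jacobsen epoxidation under the conditions of step 3 should give the epoxy acetate 5-(benzyloxy)-2-{[(2R,3S)-3-[3,4-bis(benzyloxy)phenyl]oxiran-2-yl]methyl}-3-(triisopropylsilyloxy)phenyl acetate F4. Hydrazinolysis of the aryl acetate (N2H4·H2O, THF, 0 °C) frees the phenol without forming the phenoxide, and the fallback comes back to the route at 13. This order also spares the epoxide the conditions of step 4.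

2. Step 3. The stepwise oxomanganese addition may leak through a benzylic radical to the trans-epoxide, the facial selectivity may be incomplete, and the electron-rich aryl epoxide may be opened by acid during the reaction or work-up. The fallback replaces the radical-type metal-oxo transfer by a concerted, stereospecific oxygen transfer from a titanium peroxo species. It uses the enantiomer of the di-μ-oxo titanium salalen complex [Ti(μ-O)(salalen)]2 that delivers the benzylic-S epoxide, with aqueous H2O2 in CH2Cl2 at rt. This catalyst class is used for conjugated cis-olefins and cannot scramble the olefin geometry. The fallback sets out from 6 and comes back to the route at 7 without any new compound (F0).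

3. Step 5. Benzyl alcohol may attack the strained carbonyl group with cleavage of the four-membered ring to an acyclic β-alkoxy crotonate, or the ring may open to the vinylketene, which the alcohol would then capture. The fallback separates removal of the ethyl group from introduction of the benzyl group and avoids acid and heat in the second operation. It sets out from 11, which dilute aqueous HCl should hydrolyse to the strongly acidic cyclobutane-1,3-dione F5. Mitsunobu O-alkylation of F5 with benzyl alcohol (PPh3, DIAD, THF, 0 °C) should then give the vinylogous ester, and the fallback comes back to the route at 12.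

Further compounds
F1 | step 6 | {[(4Z)-5-[3,4-bis(benzyloxy)phenyl]pent-4-en-1-yn-1-yl]oxy}triisopropylsilane | CC(C)[Si](C(C)C)(C(C)C)OC#CC/C=C\c1ccc(OCc2ccccc2)c(OCc2ccccc2)c1
F2 | step 6 | 5-(benzyloxy)-2-{(2Z)-3-[3,4-bis(benzyloxy)phenyl]prop-2-en-1-yl}-3-(triisopropylsilyloxy)phenol | Oc1cc(OCc2ccccc2)cc(O[Si](C(C)C)(C(C)C)C(C)C)c1C/C=C\c1ccc(OCc2ccccc2)c(OCc2ccccc2)c1
F3 | step 6 | 5-(benzyloxy)-2-{(2Z)-3-[3,4-bis(benzyloxy)phenyl]prop-2-en-1-yl}-3-(triisopropylsilyloxy)phenyl acetate | CC(=O)Oc1cc(OCc2ccccc2)cc(O[Si](C(C)C)(C(C)C)C(C)C)c1C/C=C\c1ccc(OCc2ccccc2)c(OCc2ccccc2)c1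
F4 | step 6 | 5-(benzyloxy)-2-{[(2R,3S)-3-[3,4-bis(benzyloxy)phenyl]oxiran-2-yl]methyl}-3-(triisopropylsilyloxy)phenyl acetate | CC(=O)Oc1cc(OCc2ccccc2)cc(O[Si](C(C)C)(C(C)C)C(C)C)c1C[C@H]1O[C@H]1c1ccc(OCc2ccccc2)c(OCc2ccccc2)c1
F0 | step 3 | none | none
F5 | step 5 | cyclobutane-1,3-dione | O=C1CC(=O)C1
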